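## Structural features

The target is a C15 bicycle whose ring A is a ten-membered carbocycle (C1–C10). Ring A is fused along C5–C6 to ring B, a butenolide made of C5, C11, the carbonyl carbon C12, the ring oxygen and C6. Ring A holds the C1 ketone, an exocyclic methylene (C14) on C2, the acetoxy stereocentre C4 (S) and a (Z)-trisubstituted C7=C8 bond with the methyl group C15; C11 carries the acetoxymethyl carbon C13. The stereocentres C4 and C6 (R) are not neighbours: both sit on the sp2 carbon C5, so their relation must be passed across the tetrasubstituted C5=C11 bond. The fragile parts are the α-methylene ketone (a strong Michael acceptor), the C6 hydrogen (doubly allylic and γ to the lactone carbonyl), the two allylic acetates and the cis alkene in a medium ring. The real difficulty is closing a ten-membered ring that contains a cis trisubstituted alkene and is bridged by a butenolide, while keeping the enone for the end. The key step uses the fact that C1, C10, C9, C8 (with C15), C7 and C6 have the carbon pattern of 4-methylcyclohex-3-enone: with C1–C6 bonded and C3–C4 open, ring A is a cyclohexenol with a C2 alkenyl group on C1 and a C5 dienyl group on C6, a 1,5-diene ready for a [3,3] shift.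

## Logic of the disconnections

35 to 34: the two acyl C–O bonds at O4 and O13 are cut. Acetates would not survive hydride bases, organometallic reagents or methanolysis, so they go on last. The gain is a diol that can be carried as ethers. The forward acylation must be mild enough for the methylene ketone.

34 to 33: the two benzylic C–O bonds are cut. Both oxygens travel as 4-methoxybenzyl ethers, so one oxidative step frees both. The forward step must cleave two allylic ethers without touching the alkenes or the butenolide. A shift of the lactone to O4 is excluded because O4 is trans to C12 across C5=C11.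

33 to 31: the O–C12 acyl bond is cut and C12 is taken back to the alcohol level. Ring B becomes a cis-2-ene-1,4-diol. The forward step must oxidize the primary allylic alcohol at C12 in preference to the C6 carbinol; the cis geometry then leads to the lactol and on to the lactone.

31 to 29 (through 30): the C6–O and C12–O bonds are cut together, and both oxygens are traced to one molecule of O2. A cycloadduct places C12–O cis to C6 about the new C5=C11 bond by construction and sets C6 by suprafacial delivery to one face. The gain is the loss of one stereocentre and two oxygens, leaving an exocyclic diene. The forward step needs the cycloaddition to outrun the ene reaction at C7=C8, and O2 must attack the diene face that is not covered by the ring.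

29 to 26 (key): C3–C4 is cut and C1–C6 is re-formed. The ten-membered ring, the (E)-C5=C6 bond, the C4 stereocentre and the methylene ketone then all come from one alkoxide. No medium ring has to be closed end to end, and the (Z)-C7=C8 bond is already fixed in a six-membered ring. The forward step requires the (1S,2S)-trans-dialkenyl arrangement, a (Z)-enol ether, a free tertiary hydroxyl and a chair pathway.

26 to 24 and 10: the C5–C11 bond is cut. A cross-coupling of an enol triflate copies a defined enolate geometry into the enol ether. An alkoxymethylene olefination of a hindered ketone gives no such control, and the key step depends on this geometry. The diene is reduced to a two-carbon oxygenated side chain and a three-carbon boronate. The coupling must proceed with retention, and the tertiary oxygen must be masked until its end.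

24 to 22 to 21: the O–S bond of the triflate and the O–Si bond are cut. An α-alkoxy ketone forms a lithium-bridged (Z)-enolate, which places the sulfonate cis to the ether oxygen. The forward steps need deprotonation at C4 rather than at C6. They also need a silyl ether on O1, because a free alkoxide β to the C5 ketone would break C1–C6 by retro-aldol cleavage, the very bond reserved for the key step.

21 to 20: the C5 carbonyl is taken back to a carbinol. While C1 is still a ketone, this carbinol is the only stable anchor for the labile C6 centre. The oxidation must be non-basic.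

20 to 17 and 7: the C1–C2 bond is cut. A 1,2-addition of an alkenylmetal builds the quaternary carbinol and sets C1 relative to C6. The reagent must add faster than it enolizes the doubly activated C6–H, and it must approach anti to the C6 side chain.

17 to 16 to 13 and 5: the C5–C6 bond is cut after a resolution. The dienolate of 13 reacts at its α-carbon, so the alkene stays at C7=C8, and the anti aldol ties C6 to a carbinol that an enzyme can read. The forward steps need α-attack, anti selectivity and discrimination of the carbinol enantiomers.

13 to 11: ring hydrogens are removed to return to the arene. A cheap arene gives the ketone position, the methyl group and the cis alkene in one reduction. The hydrolysis must stop at the unconjugated enone.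

5 to 3 to 1 and 2; 7 to 6; 10 to 9 to 8 and 6: the aldehyde carbon of 5 is traced back to a terminal alkene, and ether C–O bonds and one C–B bond are cut to reach commercial materials. Each forward step is a substitution at an allylic or benzylic carbon, an alkene cleavage or a borylation of an alkenyl bromide, and each uses its partners in a one-to-one ratio.

## Other disconnections considered

Alternative 1: The cut is C1–C2. The acyclic ynal A1 would be closed with Ni(cod)2 (zerovalent nickel), a bulky N-heterocyclic carbene and Et3SiH to the exo-methylene allylic silyl ether A2. The internal alkyne carbon bonds to the aldehyde carbon, and the carbinol configuration is irrelevant because it is oxidized later.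
- In favour: the plan is convergent; ring B and both stereocentres are made in an open chain by standard means; the methylene group and the C1 oxygen arise in the ring closure.
- Against: ten is the least favourable ring size for an end-to-end reductive closure; exo or endo selectivity rests on the ligand alone; the butenolide of A1 is a good ligand for zerovalent nickel and a possible coupling partner for the alkyne.
- Comparison: A2 needs four more operations (two desilylations, oxidation, acetylation), equal to the four that follow the chosen key step. Alternative 1 is the better plan in that it needs no photooxygenation and no strong base late. The chosen plan is the better in ring formation (a sigmatropic ring expansion), and it takes the (Z)-alkene from an arene and both stereocentres from one resolved carbinol, whereas A1 needs each set separately.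

Alternative 2: The cut is C2–C3. PMe3 would add to the vinyl ketone of the epoxy enone A3, the phosphonium enolate would open the terminal epoxide at C3, and loss of the phosphine would give the hydroxy methylene ketone A4.
- In favour: no metal is needed; the methylene ketone and the free C4 hydroxyl appear directly; the C4–O bond is never touched; A4 is only a desilylation and a double acetylation away from the target. This is the shortest endgame of the four plans and in that respect better than the chosen one.
- Against: this alkylation is established for five- and six-membered rings, and a ten-membered closure by a weakly nucleophilic zwitterion must compete with dimerization of the vinyl ketone and with attack of the phosphine on the epoxide; the epoxide of A3 is allylic to C5=C11 and can open with allylic shift; A3 carries a vinyl ketone through its preparation.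
- Comparison: on stereochemistry the two plans are equal once A3 is in hand. On step count after ring closure alternative 2 is better. On the reliability of the ring-forming event and the stability of the precursor the chosen plan is better.

Alternative 3: The cut is C9–C10. Pd2(dba)3 (zerovalent palladium) with a phosphine would ionize the twelve-membered allyl β-keto lactone A5; after loss of CO2 the C10 enolate would attack C9 to give the bis-silyl ether A6.
- In favour: a twelve-membered lactonization is easier than any ten-membered carbocyclization; the C–C bond forms inside an ion pair from a regiodefined enolate without added base; A6 is two steps from the target with no diene oxidation. In the certainty of ring closure and in late-stage simplicity this plan equals or betters the chosen one.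
- Against: the allyl complex spans C7–C8–C9, and syn/anti exchange there would erode the (Z) geometry; attack at C7 would give an eight-membered ring; the lactone oxygen on C6 is itself an allylic carboxylate of the same alkene and may ionize; the enolate may add to the methylene ketone of a second molecule.
- Comparison: the chosen plan never exposes C7=C8 to a metal and sets C4 during ring formation, and there it is better. Alternative 3 needs a long linear preparation of A5 with both stereocentres, so the overall step count is expected to be about equal or higher.

Key step: step 14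

Remark: atom labels C1–C15 are those defined under Structural features and are kept for every intermediate; PMB stands for 4-methoxybenzyl; racemic compounds are written as both enantiomers joined by a dot.

Remark: a chair rearrangement of 26, with the (1S,2S) ring configuration and the (Z)-enol ether, leads to the 4S centre of 29. The enol ether geometry is therefore secured by a stereoretentive cross-coupling of a (Z)-enol triflate, and O1 is masked as a silyl ether while C5 is a ketone.

## Route

Step 1
Reactants: 1 prop-2-en-1-ol (allyl alcohol); 2 4-methoxybenzyl chloride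
Product: 3 1-methoxy-4-[(prop-2-en-1-yloxy)methyl]benzene (allyl 4-methoxybenzyl ether)
Conditions: NaH, Bu4NI (cat.), THF/DMF, 0 °C → rt
Reagents that add atoms: none
Why: Williamson etherification of the primary allylic alkoxide with one equivalent of the benzylic chloride; the terminal alkene is not affected.

Step 2
Reactants: 3 1-methoxy-4-[(prop-2-en-1-yloxy)methyl]benzene
Product: 5 2-[(4-methoxybenzyl)oxy]acetaldehyde, via racemic diol 4 (not isolated)
Conditions: OsO4 (cat.), NaIO4, 2,6-lutidine, dioxane/H2O, rt
Reagents that add atoms: osmium tetroxide, O=[Os](=O)(=O)=O (catalytic oxygen carrier); sodium periodate, [Na+].[O-]I(=O)(=O)=O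
Why: Lemieux–Johnson cleavage: syn-dihydroxylation of the terminal alkene to 4, then periodate cleavage, which also reoxidizes osmium and releases the terminal carbon as formaldehyde. The lutidine buffer suppresses over-oxidation, and the electron-rich arene is left alone.

Step 3
Reactants: 6 2,3-dibromopropene
Product: 7 2-bromo-3-methoxyprop-1-ene
Conditions: NaOMe, MeOH, 0 °C → rt
Reagents that add atoms: sodium methoxide, [Na+].[O-]C
Why: SN2 displacement of the allylic bromide; the vinylic bromide is inert to methoxide.

Step 4
Reactants: 8 4-methoxybenzyl alcohol; 6 2,3-dibromopropene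
Product: 9 1-{[(2-bromoprop-2-en-1-yl)oxy]methyl}-4-methoxybenzene
Conditions: NaH, THF, 0 °C; then 6, rt
Reagents that add atoms: none
Why: Williamson etherification at the allylic carbon of 6.

Step 5
Reactants: 9 1-{[(2-bromoprop-2-en-1-yl)oxy]methyl}-4-methoxybenzene
Product: 10 2-{3-[(4-methoxybenzyl)oxy]prop-1-en-2-yl}-4,4,5,5-tetramethyl-1,3,2-dioxaborolane
Conditions: PdCl2(PPh3)2 (cat.), PPh3, KOPh, toluene, 50 °C
Reagents that add atoms: bis(pinacolato)diboron, CC1(C)OB(OC1(C)C)B1OC(C)(C)C(C)(C)O1
Why: Miyaura borylation of an alkenyl bromide; phenoxide is the usual base for alkenyl halides and the allylic ether is a spectator.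

Step 6
Reactants: 11 4-methylanisole
Product: 13 4-methylcyclohex-3-en-1-one, via Birch diene 12 (not isolated)
Conditions: Li, NH3 (l), t-BuOH, THF, −78 → −33 °C; then (CO2H)2, MeOH/H2O, rt
Reagents that add atoms: water, O
Why: Birch reduction leaves the methoxy and methyl groups on the two double bonds of the 1,4-diene. Oxalic acid hydrolyses the enol ether only and is too weak to move the C7=C8 bond into conjugation.

Step 7
Reactants: 13 4-methylcyclohex-3-en-1-one; 5 2-[(4-methoxybenzyl)oxy]acetaldehyde
Product: 16 racemic anti aldol (2S*)-2-{(1R*)-1-hydroxy-2-[(4-methoxybenzyl)oxy]ethyl}-4-methylcyclohex-3-en-1-one, via boron dienolate 14 (not isolated), via boron aldolate 15 (not isolated)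
Conditions: (c-C6H11)2BCl, Et3N, Et2O, −78 → 0 °C; then 5, −78 → −20 °C; pH 7 buffer, MeOH
Reagents that add atoms: none
Why: Boron-mediated aldol addition: enolization occurs at the doubly activated C6 to give the E(O) dienolate 14. It reacts at its α-carbon through a Zimmerman–Traxler chair, which gives the anti aldol and keeps C7=C8 out of conjugation.

Step 8
Reactants: 16 racemic anti aldol
Product: 17 (2S)-2-{(1R)-1-hydroxy-2-[(4-methoxybenzyl)oxy]ethyl}-4-methylcyclohex-3-en-1-one
Conditions: Amano lipase PS (immobilized), vinyl acetate, t-BuOMe, 30 °C, stopped near half conversion; chromatography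
Reagents that add atoms: none
Why: Lipase-catalysed kinetic resolution by acyl transfer. With the branched ring as the large group, the empirical size rule for lipases predicts acetylation of the (1'S)-carbinol, so 17 should be recovered as the free alcohol, with C6 held by the adjacent carbinol.

Step 9
Reactants: 7 2-bromo-3-methoxyprop-1-ene; 17 (2S)-2-{(1R)-1-hydroxy-2-[(4-methoxybenzyl)oxy]ethyl}-4-methylcyclohex-3-en-1-one
Product: 20 (1S,2S)-2-{(1R)-1-hydroxy-2-[(4-methoxybenzyl)oxy]ethyl}-1-(3-methoxyprop-1-en-2-yl)-4-methylcyclohex-3-en-1-ol, via alkenyllithium 18 (not isolated), via alkenylcerium dichloride 19 (not isolated)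
Conditions: t-BuLi, Et2O, −78 °C; CeCl3, THF, −78 °C; then 17 (19 in excess), −78 °C; aq. NH4Cl
Reagents that add atoms: none
Why: Bromine–lithium exchange, transmetalation to trivalent cerium and 1,2-addition. The weakly basic organocerium adds to the easily enolized ketone after one equivalent has been used up by the hydroxyl group. Equatorial attack anti to the C6 side chain should give the trans-dialkenyl arrangement (C1 S).

Step 10
Reactants: 20 (1S,2S)-diol
Product: 21 1-[(1R,6S)-6-hydroxy-6-(3-methoxyprop-1-en-2-yl)-3-methylcyclohex-2-en-1-yl]-2-[(4-methoxybenzyl)oxy]ethan-1-one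
Conditions: Dess–Martin periodinane, NaHCO3, CH2Cl2, 0 °C → rt
Reagents that add atoms: none
Why: Dess–Martin oxidation of the secondary alcohol under buffered, non-basic conditions, so that neither retro-aldol cleavage of C1–C6 nor migration of C7=C8 can begin; the tertiary alcohol cannot be oxidized.

Step 11
Reactants: 21 hydroxy ketone
Product: 22 1-[(1R,6S)-6-(3-methoxyprop-1-en-2-yl)-3-methyl-6-[(trimethylsilyl)oxy]cyclohex-2-en-1-yl]-2-[(4-methoxybenzyl)oxy]ethan-1-one
Conditions: Me3SiOTf, 2,6-lutidine, CH2Cl2, −78 °C
Reagents that add atoms: trimethylsilyl trifluoromethanesulfonate, C[Si](C)(C)OS(=O)(=O)C(F)(F)F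
Why: Silylation of the hindered tertiary alcohol with a silyl triflate at low temperature; as a silyl ether O1 can no longer start a retro-aldol cleavage when base is used in step 12.

Step 12
Reactants: 22 silyloxy ketone
Product: 24 (Z)-2-[(4-methoxybenzyl)oxy]-1-[(1R,6S)-6-(3-methoxyprop-1-en-2-yl)-3-methyl-6-[(trimethylsilyl)oxy]cyclohex-2-en-1-yl]ethenyl trifluoromethanesulfonate, via lithium (Z)-enolate 23 (not isolated)
Conditions: LiN(SiMe3)2, THF, −78 °C (22 added to the base); then N-(5-chloropyridin-2-yl)bis(trifluoromethanesulfonyl)imide, −78 → −40 °C; aq. NH4Cl
Reagents that add atoms: N-(5-chloropyridin-2-yl)bis(trifluoromethanesulfonyl)imide, O=S(=O)(N(c1ccc(Cl)cn1)S(=O)(=O)C(F)(F)F)C(F)(F)F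
Why: Kinetic enolization of an α-alkoxy ketone: lithium bridged between the carbonyl and ether oxygens exposes the C4 hydrogens and gives the (Z)-enolate 23, while the single C6 hydrogen lies near the carbonyl plane next to a quaternary carbon. O-Sulfonylation then fixes the geometry as the enol triflate, with the sulfonate cis to the ether oxygen.

Step 13
Reactants: 24 (Z)-enol triflate; 10 alkenylboronate
Product: 26 (1S,2S)-2-{(1Z)-1-[(4-methoxybenzyl)oxy]-3-{[(4-methoxybenzyl)oxy]methyl}buta-1,3-dien-2-yl}-1-(3-methoxyprop-1-en-2-yl)-4-methylcyclohex-3-en-1-ol, via silyl ether 25 (not isolated)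
Conditions: PdCl2(dppf) (cat.), K3PO4, THF/H2O, 50 °C; then K2CO3, MeOH, rt
Reagents that add atoms: none
Why: Suzuki–Miyaura coupling of an enol triflate with an alkenylboronate proceeds with retention at both carbons, so the ether oxygen ends cis to the new propenyl group (the (Z)-enol ether). Base-catalysed methanolysis then frees the tertiary alcohol.

Step 14
Reactants: 26 (1S,2S)-(Z)-dienyl cyclohexenol
Product: 29 (4S,5E,7Z)-4-[(4-methoxybenzyl)oxy]-5-{3-[(4-methoxybenzyl)oxy]prop-1-en-2-yl}-8-methyl-2-methylidenecyclodeca-5,7-dien-1-one, via potassium alkoxide 27 (not isolated), via potassium enolate 28 (not isolated)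
Conditions: KH, 18-crown-6, THF, 0 °C → rt; aq. NH4Cl at −20 °C
Reagents that add atoms: none
Why: KH converts 26 into the potassium alkoxide 27, whose charge, freed from the cation by the crown ether, weakens the doubly allylic C1–C6 bond. A [3,3] sigmatropic shift through a chair array of C3, C2, C1, C6, C5 and C4, with the ring bonds C1–C10 and C6–C7 equatorial, forms C3–C4 and breaks C1–C6. Ring A is therefore closed by a four-atom ring expansion and not by an end-to-end cyclization, so the entropy cost of a medium-ring closure is not paid. The equatorial ring bond at C6 makes the new C5=C6 bond (E), and C7=C8 keeps its (Z) geometry. The new stereocentre C4 is controlled by the (Z)-enol ether, which holds the ether oxygen equatorial, together with the (1S,2S) ring configuration; this combination gives 4S. The enolate 28 then expels methoxide from C14 (E1cB), which places the methylene group at C2 without a separate enolization. The step needs a chair path through the exocyclic enol ether instead of a boat path through C7=C8 (which would join C3 to the methyl-bearing C8), and a concerted rather than a dissociative course; the trans-diequatorial alkenyl groups, the steric cost at C8 and the low temperature should secure both. The closest known reaction type is the anionic oxy-Cope rearrangement of trans-1,2-dialkenylcyclohexanols to cyclodec-5-enones, here followed by β-alkoxide elimination from the enolate.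

Step 15
Reactants: 29 ten-membered methylene ketone
Product: 31 (4S,6R,7Z)-6-hydroxy-5-{1-hydroxy-3-[(4-methoxybenzyl)oxy]propan-2-ylidene}-4-[(4-methoxybenzyl)oxy]-8-methyl-2-methylidenecyclodec-7-en-1-one (hydroxymethyl C12 cis to C6 across C5=C11), via endoperoxide 30 (not isolated)
Conditions: O2, tetraphenylporphyrin (cat.), visible light, CH2Cl2, −78 °C; then thiourea, MeOH, −78 °C → rt
Reagents that add atoms: dioxygen, O=O
Why: [4+2] cycloaddition of singlet oxygen to the C6=C5–C11=C12 diene, then reduction of the O–O bond by thiourea; the suprafacial addition makes the C12 and C6 hydroxyls cis about the new C5=C11 bond. O2 should add to the diene face turned away from the C3–C2–C1 chain, a face that the 4S centre fixes through the ring conformation delivered by the chair rearrangement, and addition there gives 6R.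

Step 16
Reactants: 31 cis-ene-1,4-diol
Product: 33 butenolide bis(4-methoxybenzyl) ether (rings A and B complete; PMB on O4 and O13; 4S,6R,7Z), via lactol 32 (not isolated)
Conditions: TEMPO (cat.), PhI(OAc)2, CH2Cl2, rt
Reagents that add atoms: none
Why: Oxoammonium oxidation is selective for the primary allylic alcohol. The hydroxy aldehyde closes to lactol 32 with the cis C6 hydroxyl, and 32 is oxidized on to the lactone.

Step 17
Reactants: 33 butenolide bis(4-methoxybenzyl) ether
Product: 34 diol (4S,6R,7Z) with free hydroxyls on C4 and C13
Conditions: DDQ, CH2Cl2/pH 7 phosphate buffer, 0 °C → rt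
Reagents that add atoms: none
Why: Oxidative cleavage of 4-methoxybenzyl ethers by DDQ (benzylic hydride abstraction, then hydrolysis). The freed C4 hydroxyl cannot take over the lactone because it is trans to C12 across C5=C11.

Step 18
Reactants: 34 diol
Product: 35 target diacetate (4S,6R,7Z)
Conditions: Ac2O, pyridine, DMAP (cat.), CH2Cl2, 0 °C
Reagents that add atoms: acetic anhydride, CC(=O)OC(C)=O
Why: Acylation of a primary and a secondary allylic alcohol under nucleophilic catalysis at low temperature, which the methylene ketone should tolerate.

## Compound list

1 | prop-2-en-1-ol (allyl alcohol) | C=CCO | starting material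
2 | 4-methoxybenzyl chloride | COc1ccc(CCl)cc1 | starting material
3 | 1-methoxy-4-[(prop-2-en-1-yloxy)methyl]benzene (allyl 4-methoxybenzyl ether) | COc1ccc(COCC=C)cc1 | intermediate
4 | racemic 3-[(4-methoxybenzyl)oxy]propane-1,2-diol (not isolated) | COc1ccc(COC[C@H](O)CO)cc1.COc1ccc(COC[C@@H](O)CO)cc1 | intermediate
5 | 2-[(4-methoxybenzyl)oxy]acetaldehyde | COc1ccc(COCC=O)cc1 | intermediate
6 | 2,3-dibromopropene | C=C(Br)CBr | starting material
7 | 2-bromo-3-methoxyprop-1-ene | COCC(Br)=C | intermediate
8 | 4-methoxybenzyl alcohol | COc1ccc(CO)cc1 | starting material
9 | 1-{[(2-bromoprop-2-en-1-yl)oxy]methyl}-4-methoxybenzene | COc1ccc(COCC(Br)=C)cc1 | intermediate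
10 | 2-{3-[(4-methoxybenzyl)oxy]prop-1-en-2-yl}-4,4,5,5-tetramethyl-1,3,2-dioxaborolane | COc1ccc(COCC(=C)B2OC(C)(C)C(C)(C)O2)cc1 | intermediate
11 | 4-methylanisole | COc1ccc(C)cc1 | starting material
12 | 1-methoxy-4-methylcyclohexa-1,4-diene (not isolated) | COC1=CCC(C)=CC1 | intermediate
13 | 4-methylcyclohex-3-en-1-one | CC1=CCC(=O)CC1 | intermediate
14 | dicyclohexyl[(4-methylcyclohexa-1,3-dien-1-yl)oxy]borane (not isolated) | CC1=CC=C(OB(C2CCCCC2)C2CCCCC2)CC1 | intermediate
15 | racemic O-dicyclohexylboryl derivative of the anti aldol (not isolated) | O=C1CCC(C)=C[C@H]1[C@@H](OB(C2CCCCC2)C2CCCCC2)COCc2ccc(OC)cc2.O=C1CCC(C)=C[C@@H]1[C@H](OB(C2CCCCC2)C2CCCCC2)COCc2ccc(OC)cc2 | intermediate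
16 | racemic anti aldol, (2S*)-2-{(1R*)-1-hydroxy-2-[(4-methoxybenzyl)oxy]ethyl}-4-methylcyclohex-3-en-1-one | O=C1CCC(C)=C[C@H]1[C@@H](O)COCc2ccc(OC)cc2.O=C1CCC(C)=C[C@@H]1[C@H](O)COCc2ccc(OC)cc2 | intermediate
17 | (2S)-2-{(1R)-1-hydroxy-2-[(4-methoxybenzyl)oxy]ethyl}-4-methylcyclohex-3-en-1-one | O=C1CCC(C)=C[C@H]1[C@@H](O)COCc2ccc(OC)cc2 | intermediate
18 | (3-methoxyprop-1-en-2-yl)lithium (not isolated) | [Li]C(=C)COC | intermediate
19 | dichloro(3-methoxyprop-1-en-2-yl)cerium (not isolated) | Cl[Ce](Cl)C(=C)COC | intermediate
20 | (1S,2S)-2-{(1R)-1-hydroxy-2-[(4-methoxybenzyl)oxy]ethyl}-1-(3-methoxyprop-1-en-2-yl)-4-methylcyclohex-3-en-1-ol | COCC(=C)[C@]1(O)CCC(C)=C[C@H]1[C@@H](O)COCc2ccc(OC)cc2 | intermediate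
21 | 1-[(1R,6S)-6-hydroxy-6-(3-methoxyprop-1-en-2-yl)-3-methylcyclohex-2-en-1-yl]-2-[(4-methoxybenzyl)oxy]ethan-1-one | COCC(=C)[C@]1(O)CCC(C)=C[C@H]1C(=O)COCc2ccc(OC)cc2 | intermediate
22 | trimethylsilyl ether of 21 at the tertiary oxygen | COCC(=C)[C@]1(O[Si](C)(C)C)CCC(C)=C[C@H]1C(=O)COCc2ccc(OC)cc2 | intermediate
23 | lithium (Z)-enolate of 22, enolate oxygen cis to the ether oxygen (not isolated) | COCC(=C)[C@]1(O[Si](C)(C)C)CCC(C)=C[C@H]1/C(O[Li])=C/OCc2ccc(OC)cc2 | intermediate
24 | (Z)-enol triflate of 22, triflate cis to the ether oxygen | COCC(=C)[C@]1(O[Si](C)(C)C)CCC(C)=C[C@H]1/C(OS(=O)(=O)C(F)(F)F)=C/OCc2ccc(OC)cc2 | intermediate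
25 | trimethylsilyl ether of 26 (not isolated) | COCC(=C)[C@]1(O[Si](C)(C)C)CCC(C)=C[C@H]1/C(=C/OCc2ccc(OC)cc2)C(=C)COCc2ccc(OC)cc2 | intermediate
26 | (1S,2S)-2-{(1Z)-1-[(4-methoxybenzyl)oxy]-3-{[(4-methoxybenzyl)oxy]methyl}buta-1,3-dien-2-yl}-1-(3-methoxyprop-1-en-2-yl)-4-methylcyclohex-3-en-1-ol | COCC(=C)[C@]1(O)CCC(C)=C[C@H]1/C(=C/OCc2ccc(OC)cc2)C(=C)COCc2ccc(OC)cc2 | intermediate
27 | potassium alkoxide of 26 (not isolated) | COCC(=C)[C@]1(O[K])CCC(C)=C[C@H]1/C(=C/OCc2ccc(OC)cc2)C(=C)COCc2ccc(OC)cc2 | intermediate
28 | potassium (E)-enolate of the ring-expanded 2-(methoxymethyl) ketone, 4S,5E,7Z (not isolated) | C1/C(COC)=C(O[K])/CC/C(C)=C\C=C(\[C@H]1OCc2ccc(OC)cc2)C(=C)COCc2ccc(OC)cc2 | intermediate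
29 | (4S,5E,7Z)-4-[(4-methoxybenzyl)oxy]-5-{3-[(4-methoxybenzyl)oxy]prop-1-en-2-yl}-8-methyl-2-methylidenecyclodeca-5,7-dien-1-one | C=C1C[C@H](OCc2ccc(OC)cc2)/C(C(=C)COCc2ccc(OC)cc2)=C/C=C(/C)CCC1=O | intermediate
30 | endoperoxide, 3,6-dihydro-1,2-dioxine fused at C5–C6 with O–O joining C6 and C12, 4S,6R,7Z (not isolated) | C=C1C[C@H](OCc2ccc(OC)cc2)C3=C(COCc2ccc(OC)cc2)COO[C@@H]3/C=C(/C)CCC1=O | intermediate
31 | (4S,6R,7Z)-6-hydroxy-5-{1-hydroxy-3-[(4-methoxybenzyl)oxy]propan-2-ylidene}-4-[(4-methoxybenzyl)oxy]-8-methyl-2-methylidenecyclodec-7-en-1-one, hydroxymethyl cis to C6 | C=C1C[C@H](OCc2ccc(OC)cc2)/C(=C(/CO)COCc2ccc(OC)cc2)[C@H](O)/C=C(/C)CCC1=O | intermediate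
32 | lactol at C12, mixture of anomers, 4S,6R,7Z (not isolated) | C=C1C[C@H](OCc2ccc(OC)cc2)C3=C(COCc2ccc(OC)cc2)C(O)O[C@@H]3/C=C(/C)CCC1=O | intermediate
33 | butenolide with 4-methoxybenzyl ethers on O4 and O13, 4S,6R,7Z | C=C1C[C@H](OCc2ccc(OC)cc2)C3=C(COCc2ccc(OC)cc2)C(=O)O[C@@H]3/C=C(/C)CCC1=O | intermediate
34 | butenolide diol with free hydroxyls on C4 and C13, 4S,6R,7Z | C=C1C[C@H](O)C2=C(CO)C(=O)O[C@@H]2/C=C(/C)CCC1=O | intermediate
35 | target, diacetate at O4 and O13, 4S,6R,7Z | C=C1C[C@H](OC(C)=O)C2=C(COC(C)=O)C(=O)O[C@@H]2/C=C(/C)CCC1=O | target

## Step count and least certain steps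

Total: 18 steps (steps 1–5 make the fragments 5, 7 and 10; steps 6–18 are the main line). Longest linear sequence: 14 steps (1, 2, 7–18).

Step 14 (key step). The most likely failure is heterolytic cleavage of C1–C6 to a dienyl anion and an enone that recombine without control, with loss of configuration at C4 or bonding of C3 to C8. Conjugate addition of methoxide or of an enolate to the new methylene ketone is a further risk. The carbanion that would form at C6 is stabilized by two alkenes, and the product is a reactive acceptor in a basic medium. Fallback: a neutral, thermal rearrangement. The methanolysis in step 13 is left out and 25 is isolated. Heating 25 in toluene in base-washed sealed glass at about 180 °C should give, by a concerted siloxy-Cope shift, the trimethylsilyl enol ether of the ring-expanded ketone F1. Bu4NF in THF at −78 → 0 °C then releases the enolate 28, which loses methoxide, and the route is rejoined at 29.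

Step 15. The most likely failure is competition from the ene reaction of singlet oxygen at the electron-rich C7=C8 bond, together with poor facial selectivity if ring A changes conformation before the cycloaddition. The diene carries two allylic ether groups, has an inward substituent at C6, and is therefore not a fast partner. Fallback: a palladium-mediated 1,4-diacetoxylation, which has no ene pathway and tolerates the methylene ketone. Starting from 29, Pd(OAc)2 (divalent palladium, catalytic) with p-benzoquinone and LiOAc in AcOH/acetone without chloride should add acetate to C12 of the s-cis diene and then transfer the second acetate from palladium to C6 on the outer face, giving the 1,4-diacetate F2. The two CH2O groups on C11 can exchange places in the allyl complex only through a σ-complex at this fully substituted carbon, so the cis relation of C12 and C6 should be kept. Mg(OMe)2 in MeOH at 0 °C removes both acetyl groups, and the route is rejoined at 31.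

Step 12. The most likely failure is deprotonation at C6 instead of C4, followed by loss of the silyloxy group from C1, or partial formation of the (E)-enolate with loss of geometric purity. C6–H is allylic as well as α to the ketone. Fallback: regiocontrol by charge instead of by a protecting group. Starting from 21 (step 11 omitted), LiN(i-Pr)2 (2.2 equivalents, THF, −78 °C) forms the alkoxide–enolate dianion; a negative charge on O1 disfavours a second one on the adjacent C6 and cannot leave, and fast deprotonation at −78 °C should outrun retro-aldol cleavage. Sulfonylation as in step 12 gives the hydroxy enol triflate F3, which is coupled with 10 under the palladium conditions of step 13, and the route is rejoined at 26.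

Step 8. The most likely failure is poor discrimination of the enantiomers, because both groups on the carbinol are large, combined with slow acylation during which the aldol can dehydrate. Fallback: a covalent resolution at a stage without a labile centre. Racemic 16 is taken through step 9 to the racemic diol F4. Its secondary hydroxyl is esterified with (S)-2-methoxy-2-phenylacetic acid (dicyclohexylcarbodiimide, DMAP cat., CH2Cl2), and the diastereomeric esters are separated by chromatography. The (S)-2-methoxy-2-phenylacetate F5 of the (1S,2S,1'R) diol is cleaved with K2CO3 in MeOH, and the route is rejoined at 20.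

## Further compounds

F1 | step 14 | trimethylsilyl (E)-enol ether of the ring-expanded 2-(methoxymethyl) ketone, 4S,5E,7Z | C1/C(COC)=C(O[Si](C)(C)C)/CC/C(C)=C\C=C(\[C@H]1OCc2ccc(OC)cc2)C(=C)COCc2ccc(OC)cc2
F2 | step 15 | 1,4-diacetate of 31 (acetates on O6 and on the C12 oxygen), 4S,6R,7Z | C=C1C[C@H](OCc2ccc(OC)cc2)/C(=C(/COC(C)=O)COCc2ccc(OC)cc2)[C@H](OC(C)=O)/C=C(/C)CCC1=O
F3 | step 12 | (Z)-enol triflate of 21 with free tertiary hydroxyl | COCC(=C)[C@]1(O)CCC(C)=C[C@H]1/C(OS(=O)(=O)C(F)(F)F)=C/OCc2ccc(OC)cc2
F4 | step 8 | racemic diol, both enantiomers of 20 | COCC(=C)[C@]1(O)CCC(C)=C[C@H]1[C@@H](O)COCc2ccc(OC)cc2.COCC(=C)[C@@]1(O)CCC(C)=C[C@@H]1[C@H](O)COCc2ccc(OC)cc2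
F5 | step 8 | (S)-2-methoxy-2-phenylacetate of 20 at the secondary hydroxyl | COCC(=C)[C@]1(O)CCC(C)=C[C@H]1[C@@H](OC(=O)[C@@H](OC)c2ccccc2)COCc3ccc(OC)cc3
A1 | alternative 1 | acyclic ynal with complete butenolide, bis(tert-butyldimethylsilyl) ether | C#CC[C@H](O[Si](C)(C)C(C)(C)C)C1=C(CO[Si](C)(C)C(C)(C)C)C(=O)O[C@@H]1/C=C(/C)CCC=O
A2 | alternative 1 | ten-membered exo-methylene allylic triethylsilyl ether, one C1 epimer drawn | C=C1C[C@H](O[Si](C)(C)C(C)(C)C)C2=C(CO[Si](C)(C)C(C)(C)C)C(=O)O[C@@H]2/C=C(/C)CC[C@@H]1O[Si](CC)(CC)CC
A3 | alternative 2 | acyclic vinyl ketone with terminal epoxide and complete butenolide | C=CC(=O)CC/C(C)=C\[C@H]1OC(=O)C(CO[Si](C)(C)C(C)(C)C)=C1[C@@H]1CO1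
A4 | alternative 2 | ten-membered hydroxy methylene ketone fused to the butenolide, primary tert-butyldimethylsilyl ether | C=C1C[C@H](O)C2=C(CO[Si](C)(C)C(C)(C)C)C(=O)O[C@@H]2/C=C(/C)CCC1=O
A5 | alternative 3 | twelve-membered allyl β-keto lactone, bis(tert-butyldimethylsilyl) ether | C=C1C[C@H](O[Si](C)(C)C(C)(C)C)C2=C(CO[Si](C)(C)C(C)(C)C)C(=O)O[C@@H]2/C=C(/C)COC(=O)CC1=O
A6 | alternative 3 | complete bicyclic core as bis(tert-butyldimethylsilyl) ether | C=C1C[C@H](O[Si](C)(C)C(C)(C)C)C2=C(CO[Si](C)(C)C(C)(C)C)C(=O)O[C@@H]2/C=C(/C)CCC1=O
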